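The target climbs in the runs so far while the electrophile falls, so you bracket the electrophile used.

| setting | Sunday's | Friday's | Wednesday's | flask |
|---|---|---|---|---|
| electrophile | 0.060 M | 0.060 M | 0.090 M | 0.060 M |
| free base | 0.048 M | 0.048 M | 0.048 M | 0.0480 M |
| protonated nucleophile | 0.032 M | 0.13 M | 0.063 M | 0.0630 M |
| remark | run made earlier | run made earlier | run made earlier |  |
| time |  |  |  | 12 h |

| run | time / h | electrophile / % | target / % |
|---|---|---|---|
| Sunday's | 1.00 | 90.2 | 9.4 |
| Sunday's | 2.00 | 85.3 | 16.7 |
| Sunday's | 2.50 | 82.5 | 16.7 |
| Sunday's | 4.00 | 76.8 | 21.5 |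
| Sunday's | 6.00 | 74.2 | 26.6 |
| Sunday's | 10.0 | 70.0 | 29.8 |
| Sunday's | 15.0 | 65.1 | 29.8 |
| Friday's | 2.00 | 78.4 | 20.4 |
| Friday's | 4.00 | 69.4 | 30.4 |
| Friday's | 6.00 | 62.1 | 32.5 |
| Friday's | 8.00 | 55.6 | 39.1 |
| Friday's | 10.0 | 50.2 | 39.8 |
| Friday's | 12.0 | 46.0 | 43.8 |
| Friday's | 15.0 | 41.1 | 47.1 |
| Wednesday's | 1.00 | 86.5 | 11.1 |
| Wednesday's | 2.00 | 81.4 | 15.6 |
| Wednesday's | 4.00 | 74.5 | 23.9 |
| Wednesday's | 8.00 | 70.1 | 27.2 |
| Wednesday's | 15.0 | 58.9 | 33.3 |

(readings scatter by 1 percentage point)

1. part of the electrophile that has reacted at 12 h
2. share of the unused nucleophile that is free and not bound as protonated nucleophile, at 12 h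

- the earlier runs do not show how much of nucleophile is bound; that part of a forecast is a guess

Friday's run gives the roof. It held more protonated nucleophile than this flask and had used 54.0% at 12 h. Sunday's run held less, and between its readings it gives a floor of 32.0%. Wednesday's run raises that floor to 36.3%, with this flask's protonated nucleophile over a bigger electrophile charge.

To tighten, compare Sunday's and Friday's runs, whose other charges match. They give 11 percentage points of electrophile used for each doubling of the protonated nucleophile charge: the gain per doubling. This flask stands 0.977 doublings above Sunday's run, so your reckoning is 42.6%.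

The forecast says 46% (42% to 50%), inside the bracket but above your figure. For the free share it says 5.5% (2.5% to 12%), adding: “This is largely a guess.”

The flask gives 41.1%, inside the bracket and just under the forecast's low end. Its free share is 13.1%, above the forecast's high end.

    acid set free + free base ⇌ salt of the base, settled at all times (K = 19300 /M)
    nucleophile + acid set free ⇌ protonated nucleophile, settled at all times (K = 504 /M)
    electrophile + acid set free → side product (k = 2.08 × 10⁻⁴ /M/s)
    2 nucleophile → self-condensation product (k = 0.00131 /M/s)
    electrophile + nucleophile → acid set free + target (k = 0.00118 /M/s)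

From this flask's 41.1%, the gain per doubling of 11 points gives 55.8% at 0.16 M, and the neighbour with that charge gives 56.4%. This flask is not at rest at 12 h: 59% of its electrophile is left, while the unbound free base stands at 0.39% of its charge. Left to 120 h, this flask reaches 92.5% of electrophile used. Its target goes from 36.3% to 55.3%, a rise of 19 points. Its side product goes from 4.78% to 37.2%, a rise of 32 points.

(All runs stem from a simulated flask on assumed constants, noise included.)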